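The route rests on the C3–C4 bond of ring A (labdane numbering). The key step exploits the gem-dimethyl carbon C4 on C5, which in ring B sits 1,4 to the C8 methylene carbon: with C8 as a ketone, C4–C5–C6–C7 is the cyclobutane of (−)-verbenone (1). A Lewis acid opens the strained C7–C4 bond of a pinanone that already carries the C10 quaternary centre, the C9 side chain and a C2 silyl enol ether; the tertiary C4 cation is trapped by C3, so one operation unveils ring B and closes ring A as a trans-decalin-2,8-dione. Pinane face bias sets C10 and C9 beforehand; hydride sets C2 afterwards.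

Key step: step 7

Remark: labdane numbering (C1–C20) of the target is used for every bicyclic intermediate; in the pinane intermediates C4 is the CMe2 bridge, C6 the CH2 bridge, C5 and C7 the bridgeheads and C8 the carbonyl carbon.
Remark: the target is read as drawn, a trans-decalin (5R,10R) whose C9 side chain is anti to the C10 methyl (9S) and whose 2-acyloxy group is axial and syn to the C10 methyl (2S); C13 is S.
Assumption: 1 is used in at least 98% ee and 2 in at least 97% ee; a minor enantiomer of 1 would show up after step 4 as a separable diastereomer.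

Step 1
Reactants: 2 methyl hydrogen (R)-3-methylglutarate
Product: 4 (S)-4-methyltetrahydro-2H-pyran-2-one, via hydroxy acid 3 (not isolated)
Conditions: LiH (1.0 equiv), THF, 0 °C; LiBH4, 0 → 50 °C; then 2 M HCl, rt
Reagents that add atoms: none
Why: Chemoselective borohydride reduction of the ester in the presence of the lithium carboxylate, followed by acid-promoted lactonisation; the stereocentre is untouched and only its descriptor changes (R to S) because the priorities of the two arms switch.

Step 2
Reactants: 4 (S)-4-methyltetrahydro-2H-pyran-2-one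
Product: 6 methyl (R)-5-iodo-3-methylpentanoate, via silyl ester 5 (not isolated)
Conditions: Me3SiI, CH2Cl2, rt; then MeOH, rt
Reagents that add atoms: iodotrimethylsilane, C[Si](C)(C)I; methanol, CO
Why: Silyl iodide ring opening of the lactone (SN2 attack of iodide at the O–CH2 carbon of the O-silylated lactone) should give silyl ester 5, which the HI released on adding methanol should convert to the methyl ester (Fischer esterification); the stereocentre is not involved.

Step 3
Reactants: 1 (1S,5S)-(−)-verbenone
Product: 7 4-allyl-4,6,6-trimethyl-2-(trimethylsilyloxy)bicyclo[3.1.1]hept-2-ene (allyl anti to the CMe2 bridge)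
Conditions: allylMgBr, CuBr·SMe2, LiCl, Me3SiCl, THF, −78 °C; Et3N, cold aq NaHCO3
Reagents that add atoms: allylmagnesium bromide, C=CC[Mg]Br; chlorotrimethylsilane, C[Si](C)(C)Cl
Why: Me3SiCl-accelerated conjugate addition of an allylcopper reagent to the β,β-disubstituted enone; the reagent should attack C10 from the face anti to the CMe2 bridge, which sets the C10 quaternary centre with the allyl group trans to C4, and the enolate is trapped as its silyl enol ether.

Step 4
Reactants: 7 the silyl enol ether of step 3; 6 methyl (R)-5-iodo-3-methylpentanoate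
Product: 9 methyl (3S)-5-[4-allyl-4,6,6-trimethyl-2-oxobicyclo[3.1.1]heptan-3-yl]-3-methylpentanoate (allyl group cis to ester chain; both anti to the CMe2 bridge), via lithium enolate 8 (not isolated)
Conditions: MeLi, THF, 0 °C → rt; then HMPA, 6, −78 °C → rt
Reagents that add atoms: none
Why: Regiospecific enolate generation from the silyl enol ether by MeLi (the bridgehead C7 cannot enolise, so 8 is the only enolate), then SN2 enolate alkylation by the primary iodide; the electrophile should enter C9 from the face anti to the CMe2 bridge, placing the side chain cis to the allyl group and trans to the C10 methyl.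

Step 5
Reactants: 9 the allyl pinanone ester of step 4
Product: 10 methyl (3S)-3-methyl-5-[4,6,6-trimethyl-2-oxo-4-(2-oxopropyl)bicyclo[3.1.1]heptan-3-yl]pentanoate
Conditions: PdCl2 (10 mol %), CuCl (1 equiv), O2 (1 atm), DMF/H2O 7:1, rt
Reagents that add atoms: water, O
Why: Tsuji–Wacker oxidation; Markovnikov hydroxypalladation of the terminal alkene should give the methyl ketone, while the hindered ring ketone and the ester are inert.

Step 6
Reactants: 10 the diketone of step 5
Product: 12 methyl (3S)-5-{4-[2-(tert-butyldimethylsilyloxy)prop-2-enyl]-4,6,6-trimethyl-2-oxobicyclo[3.1.1]heptan-3-yl}-3-methylpentanoate, via lithium enolate 11 (not isolated)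
Conditions: LiN(i-Pr)2 (LDA, 1.05 equiv), THF, −78 °C; t-BuMe2SiCl, HMPA, −78 → −20 °C
Reagents that add atoms: tert-butyldimethylsilyl chloride, CC(C)(C)[Si](C)(C)Cl
Why: Kinetic enolate formation and O-silylation; the base should remove a proton of the methyl group C3, the only unhindered acidic site (C1 is neopentylic, C9–H is tertiary next to the quaternary C10, the bridgehead C7–H cannot enolise, the ester is less acidic).

Step 7
Reactants: 12 the silyl enol ether of step 6
Product: 15 methyl (3S)-3-methyl-5-[5,5,8a-trimethyl-2,7-dioxodecahydronaphthalen-1-yl]pentanoate (trans-fused; labdane 2,8-dione; C9 side chain axial), via ring-opened C4 cation 13 (not isolated), via cyclised titanium enolate 14 (not isolated)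
Conditions: TiCl4 (2.2 equiv), 2,6-di-tert-butyl-4-methylpyridine (0.3 equiv), CH2Cl2, −78 → −30 °C; then H2O
Reagents that add atoms: none
Why: Proposed new method: TiCl4 binds the C8 ketone and the strained cyclobutane bond C7–C4, which overlaps with the carbonyl π system, should heterolyse to the tertiary C4 carbocation and a C7=C8 titanium enolate (13), releasing roughly 26 kcal/mol of ring strain; the cation is captured by the CH2 terminus C3 of the tethered silyl enol ether, loss of t-BuMe2SiCl gives the C2 ketone (14), and work-up protonates C7. The closest known reaction types are the Lewis-acid cleavage of nopinone-type cyclobutyl ketones to tertiary p-menthyl cations (BBr3, AlCl3, Me3SiI) and the TiCl4-mediated α-tert-alkylation of silyl enol ethers by tertiary halides; their merger into one intramolecular cascade is the untested part. Ring A closes in a 6-endo-trig mode with respect to the enol ether double bond (6-(enolendo)), both enol carbons C2 and C3 ending up in the new ring, through a chair transition state. No new stereocentre is formed; the trans ring fusion follows from the trans relation of the C1 arm on C10 and the C4 unit on C5 set in step 3, both equatorial on ring B. The step needs C-alkylation at C3 to win over proton loss from the cation, chloride capture and aldol addition of the enol silane to C8: chloride capture and the ketone aldol are reversible under TiCl4 while C–C bond formation is not, the hindered pyridine removes HCl that would cleave the enol silane, and C9 cannot epimerise because C8 stays a C7-side enolate until work-up.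

Step 8
Reactants: 15 the dione of step 7
Product: 16 methyl (3S)-5-[7-hydroxy-5,5,8a-trimethyl-2-oxodecahydronaphthalen-1-yl]-3-methylpentanoate (labdane (2S)-2-ol; OH axial)
Conditions: LiBH(s-Bu)3 (L-Selectride, 1.05 equiv), THF, −78 °C; then H2O
Reagents that add atoms: none
Why: Bulky hydride reduction; the reagent should attack the C2 carbonyl along the equatorial trajectory, from the face opposite the syn-axial methyl groups on C10 and C4, giving the axial (2S) alcohol, while C8 is left because its axial face is blocked by the C10 methyl and its equatorial face by the axial C9 side chain.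

Step 9
Reactants: 16 the hydroxy ketone of step 8
Product: 17 methyl (3S)-3-methyl-5-[5,5,8a-trimethyl-7-(3-methylbutanoyloxy)-2-oxodecahydronaphthalen-1-yl]pentanoate
Conditions: 3-methylbutanoyl chloride, pyridine, DMAP (cat.), CH2Cl2, 0 → 40 °C
Reagents that add atoms: 3-methylbutanoyl chloride, CC(C)CC(Cl)=O
Why: DMAP-catalysed acylation (nucleophilic acyl transfer) of the hindered axial alcohol, with retention at C2.

Step 10
Reactants: 17 the keto diester of step 9
Product: 18 methyl (2S,5R,9S,10R,13S)-2-(3-methylbutanoyloxy)labd-8(17)-en-15-oate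
Conditions: Zn, CH2Br2, TiCl4, THF/CH2Cl2, 0 °C → rt
Reagents that add atoms: dibromomethane, BrCBr
Why: Takai–Lombardo methylenation; the non-basic reagent should convert the hindered, enolisable C8 ketone to the exocyclic methylene without epimerising C9 and without touching the two esters.

Step 11
Reactants: 18 the methyl ester of step 10
Product: 19 (2S,5R,9S,10R,13S)-2-(3-methylbutanoyloxy)labd-8(17)-en-15-oic acid (target)
Conditions: Me3SnOH, ClCH2CH2Cl, 80 °C; then 5% aq HCl wash
Reagents that add atoms: trimethyltin hydroxide, C[Sn](C)(C)O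
Why: Tin hydroxide ester hydrolysis, selective for the unhindered methyl ester; the isovalerate on the hindered axial C2 oxygen, the alkene and all stereocentres should be untouched.

Compound list
1 | (1S,5S)-(−)-verbenone, (1S,5S)-4,6,6-trimethylbicyclo[3.1.1]hept-3-en-2-one | O=C1C=C(C)[C@@H]2C[C@H]1C2(C)C | starting material
2 | methyl hydrogen (R)-3-methylglutarate, (3R)-5-methoxy-3-methyl-5-oxopentanoic acid | COC(=O)C[C@H](C)CC(=O)O | starting material
3 | (S)-5-hydroxy-3-methylpentanoic acid | OCC[C@H](C)CC(=O)O | intermediate
4 | (S)-4-methyltetrahydro-2H-pyran-2-one | O=C1C[C@@H](C)CCO1 | intermediate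
5 | trimethylsilyl (R)-5-iodo-3-methylpentanoate | ICC[C@H](C)CC(=O)O[Si](C)(C)C | intermediate
6 | methyl (R)-5-iodo-3-methylpentanoate | ICC[C@H](C)CC(=O)OC | intermediate
7 | 4-allyl-4,6,6-trimethyl-2-(trimethylsilyloxy)bicyclo[3.1.1]hept-2-ene, bridgeheads as in 1, allyl anti to the CMe2 bridge (labdane: C8=C9 enol ether, C10 bears CH3 and allyl) | C[Si](C)(C)OC1=C[C@](C)(CC=C)[C@@H]2C[C@H]1C2(C)C | intermediate
8 | lithium enolate of 4-allyl-4,6,6-trimethylbicyclo[3.1.1]heptan-2-one, same configuration as 7 | [Li]OC1=C[C@](C)(CC=C)[C@@H]2C[C@H]1C2(C)C | intermediate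
9 | methyl (3S)-5-[4-allyl-4,6,6-trimethyl-2-oxobicyclo[3.1.1]heptan-3-yl]-3-methylpentanoate, allyl and ester chain cis to each other and anti to the CMe2 bridge | O=C1[C@H]2C[C@H](C2(C)C)[C@@](C)(CC=C)[C@H]1CC[C@H](C)CC(=O)OC | intermediate
10 | methyl (3S)-3-methyl-5-[4,6,6-trimethyl-2-oxo-4-(2-oxopropyl)bicyclo[3.1.1]heptan-3-yl]pentanoate, configuration as 9 | O=C1[C@H]2C[C@H](C2(C)C)[C@@](C)(CC(C)=O)[C@H]1CC[C@H](C)CC(=O)OC | intermediate
11 | terminal (C2=C3) lithium enolate of the methyl ketone of 10 | O=C1[C@H]2C[C@H](C2(C)C)[C@@](C)(CC(=C)O[Li])[C@H]1CC[C@H](C)CC(=O)OC | intermediate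
12 | methyl (3S)-5-{4-[2-(tert-butyldimethylsilyloxy)prop-2-enyl]-4,6,6-trimethyl-2-oxobicyclo[3.1.1]heptan-3-yl}-3-methylpentanoate, configuration as 9 | O=C1[C@H]2C[C@H](C2(C)C)[C@@](C)(CC(=C)O[Si](C)(C)C(C)(C)C)[C@H]1CC[C@H](C)CC(=O)OC | intermediate
13 | ring-opened zwitterion: tertiary C4 carbocation on C5 of a cyclohexene whose C7=C8 enolate oxygen carries TiCl4 | C[C+](C)[C@H]1CC=C(O[Ti-](Cl)(Cl)(Cl)Cl)[C@H](CC[C@H](C)CC(=O)OC)[C@]1(C)CC(=C)O[Si](C)(C)C(C)(C)C | intermediate
14 | trichlorotitanium C7=C8 enolate of dione 15 | Cl[Ti](Cl)(Cl)OC1=CC[C@@H]2C(C)(C)CC(=O)C[C@@]2(C)[C@H]1CC[C@H](C)CC(=O)OC | intermediate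
15 | methyl (3S)-3-methyl-5-[5,5,8a-trimethyl-2,7-dioxodecahydronaphthalen-1-yl]pentanoate; trans-decalin, C10 methyl anti to C5–H, C9 side chain axial and anti to the C10 methyl (labdane 2,8-dione) | O=C1CC[C@@H]2C(C)(C)CC(=O)C[C@@]2(C)[C@H]1CC[C@H](C)CC(=O)OC | intermediate
16 | methyl (3S)-5-[7-hydroxy-5,5,8a-trimethyl-2-oxodecahydronaphthalen-1-yl]-3-methylpentanoate; labdane (2S)-2-ol, OH axial and syn to the C10 methyl | O=C1CC[C@@H]2C(C)(C)C[C@H](O)C[C@@]2(C)[C@H]1CC[C@H](C)CC(=O)OC | intermediate
17 | methyl (3S)-3-methyl-5-[5,5,8a-trimethyl-7-(3-methylbutanoyloxy)-2-oxodecahydronaphthalen-1-yl]pentanoate, configuration as 16 | O=C1CC[C@@H]2C(C)(C)C[C@H](OC(=O)CC(C)C)C[C@@]2(C)[C@H]1CC[C@H](C)CC(=O)OC | intermediate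
18 | methyl (2S,5R,9S,10R,13S)-2-(3-methylbutanoyloxy)labd-8(17)-en-15-oate | C=C1CC[C@@H]2C(C)(C)C[C@H](OC(=O)CC(C)C)C[C@@]2(C)[C@H]1CC[C@H](C)CC(=O)OC | intermediate
19 | (2S,5R,9S,10R,13S)-2-(3-methylbutanoyloxy)labd-8(17)-en-15-oic acid | C=C1CC[C@@H]2C(C)(C)C[C@H](OC(=O)CC(C)C)C[C@@]2(C)[C@H]1CC[C@H](C)CC(=O)O | target

Total step count: 11 (steps 1–11).
Longest linear sequence: 10 steps (steps 1, 2 and 4–11, from 2 to 19); step 3 makes silyl enol ether 7 from 1 in a one-step side branch that joins at step 4.

Steps most likely to fail

Step 7 (Proposed new method). The enol silane may lose its silyl group to adventitious acid before the cyclobutane opens, leaving a methyl ketone that no longer traps the cation; the cation may then be drained by proton loss, or the enol silane may add to the activated C8 carbonyl instead. The fallback uses known chemistry, sets out from 12 and returns to 15. Treating 12 with Me3SiI in CH2Cl2 at −20 °C, the known silyl iodide cleavage of nopinone-type cyclobutyl ketones, should give the ring-opened tertiary iodide F1, in which C8 is a trimethylsilyl enol ether and the C2 silyl enol ether is intact. ZnBr2 (catalytic) in CH2Cl2 at −40 °C should then close ring A by the known α-tert-alkylation of a silyl enol ether with a tertiary halide, giving the C8 trimethylsilyl enol ether of the dione F2. Brief treatment with dilute HCl in THF should hydrolyse it to 15.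

Step 4. SN2 attack by the neopentylic enolate carbon C9 on an unactivated primary iodide may be too slow, so that O-alkylation, elimination of HI from 6 or simple recovery of the ketone takes over. The fallback sets out from 7 and returns to 9, and replaces the ketone enolate by a far more nucleophilic azaenolate. Methanolysis of 7 (K2CO3, MeOH) should give 4-allyl-4,6,6-trimethylbicyclo[3.1.1]heptan-2-one F3. Condensation with Me2NNH2 (AcOH cat., EtOH, reflux) should give its N,N-dimethylhydrazone F4. LiN(i-Pr)2 in THF at 0 °C should give the lithium azaenolate F5, which can only form toward C9, and 6 should alkylate it from the face anti to the CMe2 bridge to give the C9-alkylated hydrazone F6. CuCl2 in aqueous THF at pH 7 should release ketone 9.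

Step 3. The allyl metal may add to the carbonyl carbon C8 (1,2-addition) instead of the hindered β-carbon C10. The fallback sets out from 1 and returns to 7, and turns that side reaction into the route. AllylMgBr alone (THF, −78 °C; then H2O) should add to the carbonyl from the face anti to the CMe2 bridge and give 2-allyl-4,6,6-trimethylbicyclo[3.1.1]hept-3-en-2-ol F7. KH and 18-crown-6 in THF should trigger the anionic oxy-Cope rearrangement, a [3,3] shift that moves the allyl group suprafacially from C8 to C10 on the same face, and give the potassium enolate F8. Me3SiCl should silylate it to 7.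

Further compounds
F1 | step 7 | ring-opened tertiary iodide: 2-iodopropan-2-yl group on C5, C8 trimethylsilyl enol ether (C7=C8), C2 tert-butyldimethylsilyl enol ether, C9 ester chain | CC(C)(I)[C@H]1CC=C(O[Si](C)(C)C)[C@H](CC[C@H](C)CC(=O)OC)[C@]1(C)CC(=C)O[Si](C)(C)C(C)(C)C
F2 | step 7 | C8 trimethylsilyl enol ether (C7=C8) of dione 15 | C[Si](C)(C)OC1=CC[C@@H]2C(C)(C)CC(=O)C[C@@]2(C)[C@H]1CC[C@H](C)CC(=O)OC
F3 | step 4 | 4-allyl-4,6,6-trimethylbicyclo[3.1.1]heptan-2-one, allyl anti to the CMe2 bridge | O=C1C[C@](C)(CC=C)[C@@H]2C[C@H]1C2(C)C
F4 | step 4 | N,N-dimethylhydrazone of F3 | CN(C)N=C1C[C@](C)(CC=C)[C@@H]2C[C@H]1C2(C)C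
F5 | step 4 | lithium azaenolate of F4 (C8=C9) | CN(C)N([Li])C1=C[C@](C)(CC=C)[C@@H]2C[C@H]1C2(C)C
F6 | step 4 | N,N-dimethylhydrazone of ketone 9 | CN(C)N=C1[C@H]2C[C@H](C2(C)C)[C@@](C)(CC=C)[C@H]1CC[C@H](C)CC(=O)OC
F7 | step 3 | 2-allyl-4,6,6-trimethylbicyclo[3.1.1]hept-3-en-2-ol, allyl anti to the CMe2 bridge | C=CC[C@]1(O)C=C(C)[C@@H]2C[C@H]1C2(C)C
F8 | step 3 | potassium enolate of 4-allyl-4,6,6-trimethylbicyclo[3.1.1]heptan-2-one | [K]OC1=C[C@](C)(CC=C)[C@@H]2C[C@H]1C2(C)C
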